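Ring A is disconnected at C5–C10 by a 6π electrocyclisation of a dienylketene, itself released by 4π opening of a squarate-derived cyclobutenone. In one operation this closes ring A, creates the quaternary centre C5 and delivers C7, C8, C9 and C10 as four contiguous, oxygen-bearing ring carbons, the pattern the target shows next to C5. The precursor is a 2,3-di-tert-butoxy-4-hydroxycyclobutenone carrying at C7 an (E)-trisubstituted alkenyl chain (C6=C5, C4 methyl, C3 silyl ether, protected C1 alcohol) made by anti-propargylation and carboalumination. Afterwards an enol triflate at C7, an anionic closure of ring B onto C10, acid unveiling of the C8/C9 ketol and esterifications complete the synthesis.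

Key step: step 8

Remark: atom labels C1–C10 follow the numbering of the target (ring A = C5 to C10, ring B = C10, C1 to C5); β is the face of the bicycle that carries the C5 methyl group; the minor syn isomer of step 4 and any C5 epimer from step 8 are assumed to be separable by chromatography.

Step 1
Reactants: 1 (S)-but-3-yn-2-ol
Product: 2 (S)-but-3-yn-2-yl methanesulfonate
Conditions: MsCl, Et3N, CH2Cl2, −78 °C
Reagents that add atoms: methanesulfonyl chloride, CS(=O)(=O)Cl
Why: Mesylation (O-sulfonylation) makes the propargylic leaving group without touching the C–O stereocentre, so the (S) configuration is kept.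

Step 2
Reactants: 3 propane-1,3-diol
Product: 4 3-[(4-methoxybenzyl)oxy]propan-1-ol
Conditions: NaH (1 equiv), 4-methoxybenzyl chloride, Bu4NI (cat.), THF/DMF, 0 °C to rt, diol in excess
Reagents that add atoms: 4-methoxybenzyl chloride, COc1ccc(CCl)cc1
Why: Williamson ether synthesis on the mono-alkoxide of an excess of the symmetric diol should give mainly the mono-ether.

Step 3
Reactants: 4 3-[(4-methoxybenzyl)oxy]propan-1-ol
Product: 5 3-[(4-methoxybenzyl)oxy]propanal
Conditions: TEMPO (2,2,6,6-tetramethylpiperidin-1-oxyl, cat.), PhI(OAc)2, CH2Cl2, rt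
Reagents that add atoms: none
Why: TEMPO-catalysed oxoammonium oxidation of a primary alcohol stops at the aldehyde and tolerates the PMB ether.

Step 4
Reactants: 2 (S)-but-3-yn-2-yl methanesulfonate; 5 3-[(4-methoxybenzyl)oxy]propanal
Product: 7 (3S,4R)-1-[(4-methoxybenzyl)oxy]-4-methylhex-5-yn-3-ol, via (aR)-buta-1,2-dien-1-yl(ethyl)zinc 6 (not isolated)
Conditions: Pd(OAc)2 (5 mol %), PPh3 (5 mol %), Et2Zn, THF, −78 to −20 °C; then NH4Cl (aq)
Reagents that add atoms: none
Why: Marshall propargylation, in which zerovalent palladium formed in the flask displaces the mesylate anti (SN2′), transmetalation with Et2Zn gives the configurationally defined allenylzinc 6, and its cyclic SE2′ addition to the aldehyde should give the anti adduct with C4 set as R (from the S mesylate) and C3 as S.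

Step 5
Reactants: 7 (3S,4R)-1-[(4-methoxybenzyl)oxy]-4-methylhex-5-yn-3-ol
Product: 8 (3S,4R)-1-[(4-methoxybenzyl)oxy]-4-methyl-3-[(triisopropylsilyl)oxy]hex-5-yne
Conditions: TIPSOTf, 2,6-lutidine, CH2Cl2, −78 to 0 °C
Reagents that add atoms: triisopropylsilyl trifluoromethanesulfonate, CC(C)[Si](C(C)C)(C(C)C)OS(=O)(=O)C(F)(F)F
Why: Silylation of the secondary alcohol with a silyl triflate; the bulky triisopropylsilyl ether is chosen because it survives organolithiums, amide bases and trifluoroacetic acid and enlarges the C3 branch that shields one alkene face in step 8.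

Step 6
Reactants: 8 (3S,4R)-1-[(4-methoxybenzyl)oxy]-4-methyl-3-[(triisopropylsilyl)oxy]hex-5-yne
Product: 10 (1E,3R,4S)-1-iodo-6-[(4-methoxybenzyl)oxy]-2,3-dimethyl-4-[(triisopropylsilyl)oxy]hex-1-ene, via (E)-alkenyl(dimethyl)alane 9 (not isolated)
Conditions: AlMe3, Cp2ZrCl2 (0.25 equiv), CH2Cl2, 0 °C to rt; then I2, THF, −30 to 0 °C
Reagents that add atoms: trimethylaluminium, C[Al](C)C; iodine, II
Why: Negishi zirconium-catalysed carboalumination adds CH3 (to C5) and aluminium (to C6) syn across the terminal alkyne, and iodinolysis of the C–Al bond with retention gives the (E)-trisubstituted alkenyl iodide.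

Step 7
Reactants: 10 (1E,3R,4S)-1-iodo-6-[(4-methoxybenzyl)oxy]-2,3-dimethyl-4-[(triisopropylsilyl)oxy]hex-1-ene; 11 di-tert-butyl squarate (3,4-di-tert-butoxycyclobut-3-ene-1,2-dione)
Product: 13 2,3-di-tert-butoxy-4-hydroxy-4-[(1E,3R,4S)-6-[(4-methoxybenzyl)oxy]-2,3-dimethyl-4-[(triisopropylsilyl)oxy]hex-1-en-1-yl]cyclobut-2-en-1-one (both epimers at the carbinol carbon C7), via (E)-alkenyllithium 12 (not isolated)
Conditions: t-BuLi (2 equiv), Et2O, −78 °C; then 11, THF, −78 °C; NH4Cl (aq)
Reagents that add atoms: none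
Why: Iodine–lithium exchange retains the alkene geometry and the alkenyllithium adds 1,2 to one carbonyl of the squarate at −78 °C (the remaining carbonyl then being a deactivated vinylogous ester), the carbinol carbon C7 forming as both epimers, which is immaterial because C7 becomes sp2 in step 8.

Step 8
Reactants: 13 2,3-di-tert-butoxy-4-hydroxy-4-[(1E,3R,4S)-6-[(4-methoxybenzyl)oxy]-2,3-dimethyl-4-[(triisopropylsilyl)oxy]hex-1-en-1-yl]cyclobut-2-en-1-one
Product: 16 (5R)-2,3-di-tert-butoxy-5-methyl-5-[(2R,3S)-5-[(4-methoxybenzyl)oxy]-3-[(triisopropylsilyl)oxy]pentan-2-yl]cyclohex-2-ene-1,4-dione, via (Z)-dienylketene 14 (not isolated), via 4-hydroxycyclohexa-2,4-dienone tautomer 15 (not isolated)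
Conditions: toluene (degassed, dilute), 110 °C
Reagents that add atoms: none
Why: Heat opens the cyclobutenone by a conrotatory 4π electrocyclic cleavage of the C7–C10 bond with the donor hydroxyl rotating outward, so the alkenyl group ends cis to the ketene in 14; the ketene carbon C10 then bonds to C5 in a disrotatory 6π electrocyclisation and dienol 15 tautomerises to the 1,4-dione because the fully substituted C5 blocks aromatisation. The closest known reaction type is the thermal ring expansion of squarate-derived 4-alkenyl-4-hydroxycyclobutenones (Moore rearrangement), which stops at a cyclohex-2-ene-1,4-dione when the alkene terminus carries two carbon substituents. Ring A is thus closed by a thermal 6π electrocyclisation forming the C5–C10 bond, with the C5 methyl inside and the C4 branch outside as fixed by the (E)-alkene. The new quaternary centre C5 is controlled by the neighbouring C4 stereocentre: allylic 1,2-strain with the C5 methyl keeps the C4–H bond on the methyl side, the large C3 silyloxyalkyl branch stands perpendicular to the alkene, and the ketene carbon bonds to the opposite face, which for the (E)-alkene and (4R) centre gives (5R). The step needs this facial selectivity, which rests only on the steric difference at C4 (enlarged by the triisopropylsilyl ether) and is the weak point, and it needs outward rotation of the hydroxyl, which the donor substituent secures electronically.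

Step 9
Reactants: 16 (5R)-2,3-di-tert-butoxy-5-methyl-5-[(2R,3S)-5-[(4-methoxybenzyl)oxy]-3-[(triisopropylsilyl)oxy]pentan-2-yl]cyclohex-2-ene-1,4-dione
Product: 18 (3S)-5,6-di-tert-butoxy-3-methyl-4-oxo-3-[(2R,3S)-5-[(4-methoxybenzyl)oxy]-3-[(triisopropylsilyl)oxy]pentan-2-yl]cyclohexa-1,5-dien-1-yl trifluoromethanesulfonate (C7 enol triflate), via potassium dienolate 17 (not isolated)
Conditions: KN(SiMe3)2, THF, −78 °C; then PhNTf2, −78 to 0 °C
Reagents that add atoms: N-phenylbis(trifluoromethanesulfonimide), O=S(=O)(N(c1ccccc1)S(=O)(=O)C(F)(F)F)C(F)(F)F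
Why: C6 carries the only acidic hydrogens, so a single dienolate forms and O-triflation (enol triflate formation) fixes the C6=C7 double bond regiospecifically, which an addition–dehydration sequence at C7 could not guarantee because such a carbinol would ionise toward C9.

Step 10
Reactants: 18 C7 enol triflate
Product: 19 (3S)-5,6-di-tert-butoxy-3-[(2R,3S)-5-hydroxy-3-[(triisopropylsilyl)oxy]pentan-2-yl]-3-methyl-4-oxocyclohexa-1,5-dien-1-yl trifluoromethanesulfonate
Conditions: DDQ (2,3-dichloro-5,6-dicyano-1,4-benzoquinone), CH2Cl2/pH 7 buffer, 0 °C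
Reagents that add atoms: none
Why: Oxidative cleavage of the PMB ether by DDQ (oxidation of the electron-rich arene, then hydrolysis of the benzylic oxocarbenium ion) under buffered conditions, the acceptor-substituted dienone being too electron-poor to be oxidised.

Step 11
Reactants: 19 primary alcohol
Product: 20 (3S)-5,6-di-tert-butoxy-3-[(2R,3S)-5-iodo-3-[(triisopropylsilyl)oxy]pentan-2-yl]-3-methyl-4-oxocyclohexa-1,5-dien-1-yl trifluoromethanesulfonate
Conditions: PPh3, I2, imidazole, CH2Cl2, 0 °C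
Reagents that add atoms: iodine, II
Why: Appel-type iodination (Garegg–Samuelsson conditions) converts the primary alcohol through its alkoxyphosphonium ion into the iodide by SN2 at unhindered C1 under neutral conditions.

Step 12
Reactants: 20 primary iodide
Product: 22 (3S,4R,5S,10R)-8,9-di-tert-butoxy-10-hydroxy-4,5-dimethyl-3-[(triisopropylsilyl)oxy]bicyclo[4.4.0]deca-6,8-dien-7-yl trifluoromethanesulfonate (target numbering; cis-fused; 10-OH β), via primary alkyllithium 21 (not isolated)
Conditions: t-BuLi (2 equiv), Et2O/pentane, −78 °C; then NH4Cl (aq)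
Reagents that add atoms: none
Why: Iodine–lithium exchange at the primary iodide is faster than attack of t-BuLi on the dienone or the triflate, and the alkyllithium adds 1,2 to the C10 ketone in a six-membered anionic closure (intramolecular Barbier-type, Parham-like cyclisation, preferred here to a one-electron reductant that would reduce the dienone); because ring A is flat and the tether hangs from C5 on one face, C1 must bond to that same face of C10, which gives the cis-fused bicycle with the C10 hydroxyl cis to the C5 methyl.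

Step 13
Reactants: 22 bicyclic dienyl triflate
Product: 24 (3S,4R,5S,9S,10R)-9,10-dihydroxy-4,5-dimethyl-8-oxo-3-[(triisopropylsilyl)oxy]bicyclo[4.4.0]dec-6-en-7-yl trifluoromethanesulfonate (target numbering; 9-OH α; 10-OH β), via C9 tert-butyl ether ketone 23 (not isolated)
Conditions: CF3CO2H, CH2Cl2, −20 to 0 °C; then NaHCO3 (aq)
Reagents that add atoms: none
Why: Brønsted-acid cleavage of the tert-butyl enol ethers, in which protonation at C9 of the C8 enol ether gives a C8 oxocarbenium ion conjugated with C6=C7 that loses isobutene to the enone (this conjugation fixes the ketone at C8), the remaining C9 tert-butyl ether of 23 is cleaved by the same acid (E1), and C9 should be protonated on the β face, axially and anti to the axial C1–C10 bond in the cis-decalin conformer that keeps the C3 and C5 substituents equatorial on ring B, which places the C9 oxygen equatorial and trans to the C10 hydroxyl (9S), while the silyl ether and the vinyl triflate tolerate the acid.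

Step 14
Reactants: 24 ketol triflate
Product: 25 (3S,4R,5S,9S,10R)-10-hydroxy-4,5-dimethyl-9-[(Z)-2-methylbut-2-enoyloxy]-8-oxo-3-[(triisopropylsilyl)oxy]bicyclo[4.4.0]dec-6-en-7-yl trifluoromethanesulfonate (target numbering)
Conditions: angelic acid, 2,4,6-trichlorobenzoyl chloride, Et3N, toluene, rt; then 24, 70 °C
Reagents that add atoms: angelic acid [(Z)-2-methylbut-2-enoic acid], C/C=C(/C)C(=O)O
Why: Yamaguchi-type esterification through the mixed 2,4,6-trichlorobenzoic anhydride acylates only the secondary C9 hydroxyl (the tertiary C10 hydroxyl is inert) and, run without a nucleophilic catalyst, should avoid isomerisation of the angelate to the tiglate.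

Step 15
Reactants: 25 angelate
Product: 26 (3S,4R,5S,9S,10R)-3,10-dihydroxy-4,5-dimethyl-9-[(Z)-2-methylbut-2-enoyloxy]-8-oxobicyclo[4.4.0]dec-6-en-7-yl trifluoromethanesulfonate (target numbering)
Conditions: HF·pyridine, pyridine, THF, 0 °C to rt
Reagents that add atoms: none
Why: Fluoride-mediated desilylation removes the secondary triisopropylsilyl ether, and the esters, the vinyl triflate and the β-hydroxy ketone are stable to this buffered reagent.

Step 16
Reactants: 26 C3 alcohol
Product: 27 (3S,4R,5S,9S,10R)-3-acetoxy-10-hydroxy-4,5-dimethyl-9-[(Z)-2-methylbut-2-enoyloxy]-8-oxobicyclo[4.4.0]dec-6-en-7-yl trifluoromethanesulfonate (target numbering)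
Conditions: Ac2O, pyridine, 4-(dimethylamino)pyridine (cat.), CH2Cl2, 0 °C
Reagents that add atoms: acetic anhydride, CC(=O)OC(C)=O
Why: Acetylation of the secondary C3 alcohol under standard acyl-transfer catalysis, the hindered tertiary C10 hydroxyl remaining free.

Step 17
Reactants: 27 acetate triflate
Product: 29 CNP0196241.1 [(3S,4R,5R,9S,10R)-3-acetoxy-7-acetyl-10-hydroxy-4,5-dimethyl-8-oxobicyclo[4.4.0]dec-6-en-9-yl (Z)-2-methylbut-2-enoate; target numbering], via 1-ethoxyvinyl dienone 28 (not isolated)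
Conditions: tributyl(1-ethoxyvinyl)stannane, Pd(PPh3)4 (cat.), LiCl, CuI (cat.), THF, 60 °C; then 1 M HCl (aq), THF, 0 °C
Reagents that add atoms: tributyl(1-ethoxyvinyl)stannane, CCCC[Sn](CCCC)(CCCC)C(=C)OCC; water, O
Why: Stille coupling of the α-triflyloxy enone with the 1-ethoxyvinylstannane (an acetyl anion equivalent), followed by hydrolysis of the enol ether on acidic work-up, installs the C7 acetyl group last, so the electrophilic 2-acyl enone is not carried through other steps.

Compound list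
1 | (S)-but-3-yn-2-ol | C[C@H](O)C#C | starting material
2 | (S)-but-3-yn-2-yl methanesulfonate | C[C@H](OS(C)(=O)=O)C#C | intermediate
3 | propane-1,3-diol | OCCCO | starting material
4 | 3-[(4-methoxybenzyl)oxy]propan-1-ol | COc1ccc(COCCCO)cc1 | intermediate
5 | 3-[(4-methoxybenzyl)oxy]propanal | COc1ccc(COCCC=O)cc1 | intermediate
6 | (aR)-buta-1,2-dien-1-yl(ethyl)zinc | CC[Zn][CH]=[C@]=[CH]C | intermediate (not isolated)
7 | (3S,4R)-1-[(4-methoxybenzyl)oxy]-4-methylhex-5-yn-3-ol | C#C[C@@H](C)[C@@H](O)CCOCc1ccc(OC)cc1 | intermediate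
8 | (3S,4R)-1-[(4-methoxybenzyl)oxy]-4-methyl-3-[(triisopropylsilyl)oxy]hex-5-yne | C#C[C@@H](C)[C@@H](O[Si](C(C)C)(C(C)C)C(C)C)CCOCc1ccc(OC)cc1 | intermediate
9 | (E)-alkenyl(dimethyl)alane from 8 (CH3 on C5; AlMe2 on C6) | C[Al](C)/C=C(\C)[C@@H](C)[C@@H](O[Si](C(C)C)(C(C)C)C(C)C)CCOCc1ccc(OC)cc1 | intermediate (not isolated)
10 | (1E,3R,4S)-1-iodo-6-[(4-methoxybenzyl)oxy]-2,3-dimethyl-4-[(triisopropylsilyl)oxy]hex-1-ene | I/C=C(\C)[C@@H](C)[C@@H](O[Si](C(C)C)(C(C)C)C(C)C)CCOCc1ccc(OC)cc1 | intermediate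
11 | di-tert-butyl squarate (3,4-di-tert-butoxycyclobut-3-ene-1,2-dione) | CC(C)(C)OC1=C(OC(C)(C)C)C(=O)C1=O | starting material
12 | (E)-alkenyllithium from 10 (Li in place of I) | [Li]/C=C(\C)[C@@H](C)[C@@H](O[Si](C(C)C)(C(C)C)C(C)C)CCOCc1ccc(OC)cc1 | intermediate (not isolated)
13 | 2,3-di-tert-butoxy-4-hydroxy-4-[(1E,3R,4S)-6-[(4-methoxybenzyl)oxy]-2,3-dimethyl-4-[(triisopropylsilyl)oxy]hex-1-en-1-yl]cyclobut-2-en-1-one (both C7 carbinol epimers) | CC(C)(C)OC1=C(OC(C)(C)C)C(O)(/C=C(\C)[C@@H](C)[C@@H](O[Si](C(C)C)(C(C)C)C(C)C)CCOCc2ccc(OC)cc2)C1=O | intermediate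
14 | (Z)-dienylketene (ketene carbon C10; C9 and C6 cis across C8=C7; C5=C6 E) | O=C=C(OC(C)(C)C)/C(OC(C)(C)C)=C(O)\C=C(/C)[C@@H](C)[C@@H](O[Si](C(C)C)(C(C)C)C(C)C)CCOCc1ccc(OC)cc1 | intermediate (not isolated)
15 | 2,3-di-tert-butoxy-4-hydroxy-6-methyl-6-[(2R,3S)-5-[(4-methoxybenzyl)oxy]-3-[(triisopropylsilyl)oxy]pentan-2-yl]cyclohexa-2,4-dien-1-one (dienol tautomer of 16; C5 as in 16) | CC(C)(C)OC1=C(OC(C)(C)C)C(O)=C[C@@](C)(C1=O)[C@@H](C)[C@@H](O[Si](C(C)C)(C(C)C)C(C)C)CCOCc1ccc(OC)cc1 | intermediate (not isolated)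
16 | (5R)-2,3-di-tert-butoxy-5-methyl-5-[(2R,3S)-5-[(4-methoxybenzyl)oxy]-3-[(triisopropylsilyl)oxy]pentan-2-yl]cyclohex-2-ene-1,4-dione | CC(C)(C)OC1=C(OC(C)(C)C)C(=O)C[C@@](C)(C1=O)[C@@H](C)[C@@H](O[Si](C(C)C)(C(C)C)C(C)C)CCOCc1ccc(OC)cc1 | intermediate
17 | potassium dienolate of 16 (C6=C7–OK) | CC(C)(C)OC1=C(OC(C)(C)C)C([O-])=C[C@@](C)(C1=O)[C@@H](C)[C@@H](O[Si](C(C)C)(C(C)C)C(C)C)CCOCc1ccc(OC)cc1.[K+] | intermediate (not isolated)
18 | (3S)-5,6-di-tert-butoxy-3-methyl-4-oxo-3-[(2R,3S)-5-[(4-methoxybenzyl)oxy]-3-[(triisopropylsilyl)oxy]pentan-2-yl]cyclohexa-1,5-dien-1-yl trifluoromethanesulfonate | CC(C)(C)OC1=C(OC(C)(C)C)C(OS(=O)(=O)C(F)(F)F)=C[C@@](C)(C1=O)[C@@H](C)[C@@H](O[Si](C(C)C)(C(C)C)C(C)C)CCOCc1ccc(OC)cc1 | intermediate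
19 | (3S)-5,6-di-tert-butoxy-3-[(2R,3S)-5-hydroxy-3-[(triisopropylsilyl)oxy]pentan-2-yl]-3-methyl-4-oxocyclohexa-1,5-dien-1-yl trifluoromethanesulfonate | CC(C)(C)OC1=C(OC(C)(C)C)C(OS(=O)(=O)C(F)(F)F)=C[C@@](C)(C1=O)[C@@H](C)[C@@H](O[Si](C(C)C)(C(C)C)C(C)C)CCO | intermediate
20 | (3S)-5,6-di-tert-butoxy-3-[(2R,3S)-5-iodo-3-[(triisopropylsilyl)oxy]pentan-2-yl]-3-methyl-4-oxocyclohexa-1,5-dien-1-yl trifluoromethanesulfonate | CC(C)(C)OC1=C(OC(C)(C)C)C(OS(=O)(=O)C(F)(F)F)=C[C@@](C)(C1=O)[C@@H](C)[C@@H](O[Si](C(C)C)(C(C)C)C(C)C)CCI | intermediate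
21 | primary alkyllithium from 20 (Li in place of I) | CC(C)(C)OC1=C(OC(C)(C)C)C(OS(=O)(=O)C(F)(F)F)=C[C@@](C)(C1=O)[C@@H](C)[C@@H](O[Si](C(C)C)(C(C)C)C(C)C)CC[Li] | intermediate (not isolated)
22 | (3S,4R,5S,10R)-8,9-di-tert-butoxy-10-hydroxy-4,5-dimethyl-3-[(triisopropylsilyl)oxy]bicyclo[4.4.0]deca-6,8-dien-7-yl trifluoromethanesulfonate (target numbering; cis-fused) | CC(C)(C)OC1=C(OC(C)(C)C)C(OS(=O)(=O)C(F)(F)F)=C[C@]2(C)[C@@H](C)[C@@H](O[Si](C(C)C)(C(C)C)C(C)C)CC[C@]12O | intermediate
23 | (3S,4R,5S,9S,10R)-9-tert-butoxy-10-hydroxy-4,5-dimethyl-8-oxo-3-[(triisopropylsilyl)oxy]bicyclo[4.4.0]dec-6-en-7-yl trifluoromethanesulfonate (target numbering) | CC(C)(C)O[C@@H]1C(=O)C(OS(=O)(=O)C(F)(F)F)=C[C@]2(C)[C@@H](C)[C@@H](O[Si](C(C)C)(C(C)C)C(C)C)CC[C@]12O | intermediate (not isolated)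
24 | (3S,4R,5S,9S,10R)-9,10-dihydroxy-4,5-dimethyl-8-oxo-3-[(triisopropylsilyl)oxy]bicyclo[4.4.0]dec-6-en-7-yl trifluoromethanesulfonate (target numbering) | O[C@@H]1C(=O)C(OS(=O)(=O)C(F)(F)F)=C[C@]2(C)[C@@H](C)[C@@H](O[Si](C(C)C)(C(C)C)C(C)C)CC[C@]12O | intermediate
25 | (3S,4R,5S,9S,10R)-10-hydroxy-4,5-dimethyl-9-[(Z)-2-methylbut-2-enoyloxy]-8-oxo-3-[(triisopropylsilyl)oxy]bicyclo[4.4.0]dec-6-en-7-yl trifluoromethanesulfonate (target numbering) | C/C=C(/C)C(=O)O[C@@H]1C(=O)C(OS(=O)(=O)C(F)(F)F)=C[C@]2(C)[C@@H](C)[C@@H](O[Si](C(C)C)(C(C)C)C(C)C)CC[C@]12O | intermediate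
26 | (3S,4R,5S,9S,10R)-3,10-dihydroxy-4,5-dimethyl-9-[(Z)-2-methylbut-2-enoyloxy]-8-oxobicyclo[4.4.0]dec-6-en-7-yl trifluoromethanesulfonate (target numbering) | C/C=C(/C)C(=O)O[C@@H]1C(=O)C(OS(=O)(=O)C(F)(F)F)=C[C@]2(C)[C@@H](C)[C@@H](O)CC[C@]12O | intermediate
27 | (3S,4R,5S,9S,10R)-3-acetoxy-10-hydroxy-4,5-dimethyl-9-[(Z)-2-methylbut-2-enoyloxy]-8-oxobicyclo[4.4.0]dec-6-en-7-yl trifluoromethanesulfonate (target numbering) | C/C=C(/C)C(=O)O[C@@H]1C(=O)C(OS(=O)(=O)C(F)(F)F)=C[C@]2(C)[C@@H](C)[C@@H](OC(C)=O)CC[C@]12O | intermediate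
28 | (3S,4R,5R,9S,10R)-3-acetoxy-7-(1-ethoxyvinyl)-10-hydroxy-4,5-dimethyl-8-oxobicyclo[4.4.0]dec-6-en-9-yl (Z)-2-methylbut-2-enoate (target numbering) | C/C=C(/C)C(=O)O[C@@H]1C(=O)C(C(=C)OCC)=C[C@]2(C)[C@@H](C)[C@@H](OC(C)=O)CC[C@]12O | intermediate (not isolated)
29 | CNP0196241.1, (3S,4R,5R,9S,10R)-3-acetoxy-7-acetyl-10-hydroxy-4,5-dimethyl-8-oxobicyclo[4.4.0]dec-6-en-9-yl (Z)-2-methylbut-2-enoate (target numbering) | C/C=C(/C)C(=O)O[C@@H]1C(=O)C(C(C)=O)=C[C@]2(C)[C@@H](C)[C@@H](OC(C)=O)CC[C@]12O | target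

Total step count: 17. Longest linear sequence: 16 steps (from 3, steps 2 to 17).

Steps most likely to fail

Step 8. What may go wrong: low facial selectivity at C5 in the 6π closure at 110 °C, since only a small steric difference separates the two transition states, and capture of the ketene by the free C7 hydroxyl (lactonisation) if the closure is slow. Fallback: from 13 the tertiary hydroxyl is silylated (Me3SiCl, Et3N) to the trimethylsilyl ether F1. The four-membered ring is then opened photochemically (UV light, toluene, about −40 °C) instead of thermally. The ketene then closes at low temperature, where the same energy difference should give a higher facial ratio and no hydroxyl is left to trap the ketene. This should give the 4-silyloxycyclohexa-2,4-dienone (silyl dienol ether) F2. Potassium tert-butoxide cleaves its O–Si bond to the potassium dienolate 17, which is triflated with PhNTf2 as in step 9, and the route is rejoined at 18.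

Step 13. What may go wrong: acid-induced ionisation of the tertiary allylic C10 hydroxyl, assisted by the C8 enol ether oxygen (loss of water and allylic transposition to a cross-conjugated dienone), in competition with protonation at C9; protonation of C9 from the α face would in addition give the C9 epimer. Fallback: from 22 the C10 hydroxyl is first capped as its triethylsilyl ether F4 (Et3SiOTf, 2,6-lutidine), which resists ionisation. CF3CO2H followed by water then removes both tert-butyl groups and the silyl group. With the bulky silyloxy group on the β face, protonation is expected from the α face and should give the 9β-hydroxy epimer F5. Mitsunobu esterification of F5 with angelic acid (PPh3, diisopropyl azodicarboxylate) installs the angelate with inversion at C9 and rejoins the route at 25; an α-keto carbinol is a good SN2 substrate and the cis C10 hydroxyl cannot close an epoxide. Should 24 form instead, it enters step 14 unchanged.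

Step 12. What may go wrong: electron transfer or direct addition of t-BuLi to the electron-poor dienone, attack at the triflate sulfur, or conjugate addition of the alkyllithium at C6 instead of 1,2-addition at C10. Fallback: ring B is closed before the triflate is made. From 16, DDQ removes the PMB group to give the primary alcohol F6, and PPh3/I2/imidazole gives the primary iodide F7. LiN(SiMe3)2 at −78 °C converts the C7 ketone into its lithium enolate F8, which removes the acidic C6 hydrogens and makes C6 nucleophilic; enolate alkylation by the iodide is slow at this temperature. t-BuLi then effects the exchange, the alkyllithium closes onto C10, and protonation gives the bicyclic hydroxy enone F9. KN(SiMe3)2 (2 equiv) and PhNTf2 convert F9 into the enol triflate, rejoining the route at 22.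

Further compounds
F1 | step 8 | trimethylsilyl ether of 13 | CC(C)(C)OC1=C(OC(C)(C)C)C(O[Si](C)(C)C)(/C=C(\C)[C@@H](C)[C@@H](O[Si](C(C)C)(C(C)C)C(C)C)CCOCc2ccc(OC)cc2)C1=O
F2 | step 8 | 2,3-di-tert-butoxy-6-methyl-6-[(2R,3S)-5-[(4-methoxybenzyl)oxy]-3-[(triisopropylsilyl)oxy]pentan-2-yl]-4-[(trimethylsilyl)oxy]cyclohexa-2,4-dien-1-one | CC(C)(C)OC1=C(OC(C)(C)C)C(O[Si](C)(C)C)=C[C@@](C)(C1=O)[C@@H](C)[C@@H](O[Si](C(C)C)(C(C)C)C(C)C)CCOCc1ccc(OC)cc1
F4 | step 13 | C10 triethylsilyl ether of 22 | CC(C)(C)OC1=C(OC(C)(C)C)C(OS(=O)(=O)C(F)(F)F)=C[C@]2(C)[C@@H](C)[C@@H](O[Si](C(C)C)(C(C)C)C(C)C)CC[C@]12O[Si](CC)(CC)CC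
F5 | step 13 | C9 epimer of 24 (9β-hydroxy) | O[C@H]1C(=O)C(OS(=O)(=O)C(F)(F)F)=C[C@]2(C)[C@@H](C)[C@@H](O[Si](C(C)C)(C(C)C)C(C)C)CC[C@]12O
F6 | step 12 | (5R)-2,3-di-tert-butoxy-5-[(2R,3S)-5-hydroxy-3-[(triisopropylsilyl)oxy]pentan-2-yl]-5-methylcyclohex-2-ene-1,4-dione | CC(C)(C)OC1=C(OC(C)(C)C)C(=O)C[C@@](C)(C1=O)[C@@H](C)[C@@H](O[Si](C(C)C)(C(C)C)C(C)C)CCO
F7 | step 12 | (5R)-2,3-di-tert-butoxy-5-[(2R,3S)-5-iodo-3-[(triisopropylsilyl)oxy]pentan-2-yl]-5-methylcyclohex-2-ene-1,4-dione | CC(C)(C)OC1=C(OC(C)(C)C)C(=O)C[C@@](C)(C1=O)[C@@H](C)[C@@H](O[Si](C(C)C)(C(C)C)C(C)C)CCI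
F8 | step 12 | lithium enolate of F7 (C6=C7–OLi) | CC(C)(C)OC1=C(OC(C)(C)C)C([O-])=C[C@@](C)(C1=O)[C@@H](C)[C@@H](O[Si](C(C)C)(C(C)C)C(C)C)CCI.[Li+]
F9 | step 12 | cis-fused 8,9-di-tert-butoxy-10-hydroxy-4,5-dimethyl-3-[(triisopropylsilyl)oxy]bicyclo[4.4.0]dec-8-en-7-one (target numbering) | CC(C)(C)OC1=C(OC(C)(C)C)C(=O)C[C@]2(C)[C@@H](C)[C@@H](O[Si](C(C)C)(C(C)C)C(C)C)CC[C@]12O
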